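**One step.** In a one-step picture first product keeps climbing, so its peak is the end of the run. The steps thought possible carry it onward, so a peak inside the run needs two clocks.

- beta: starting material 0.050 M; gas 24 mM (held); run made earlier
- flask: starting material 0.10 M; gas 24 mM (held); time 30 h

- beta (time / h: first product / %, starting material / %): 0.200: 0.7, 99.7; 0.667: 1.4, 96.4; 1.00: 2.6, 92.7; 1.50: 4.1, 91.3; 2.50: 6.5, 83.9; 3.00: 7.6, 81.3

(readings scatter by 0.5 percentage points)

- at the start none of reagent is dissolved
- steps thought possible: starting material + reagent -> first product; starting material + reagent -> other mono adduct; reagent + first product -> bis adduct; reagent + other mono adduct -> bis adduct; gas <-> reagent; first product <-> isomer of the product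

* time up to 30 h at which first product stands highest
* the amount of first product, in percent of the starting material charged, at that time

**First clock.** I took the last beta reading, 81.3% of starting material at 3.00 h, as pseudo-first-order decay. That gave T, the half-life of starting material, 10.0 h. I assumed that T carried over to the flask with its charge of 0.10 M.

**Second clock.** The other clock is the half-life of first product against its losses. With both first order, equal half-lives put the peak at the mean life of starting material, 14.5 h; a shorter half-life of first product puts it earlier, a longer one later. The beta readings of first product were still rising at the last one, 7.6%, so I left that ratio open and kept this mark.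

**Forecast.** The forecast gave 21% at 20 h, later than my mark, and it said “The runs barely show first product's loss”.

**The flask.** The flask gave 12.6% at 9.25 h, earlier than the mark.

    starting material + reagent → first product (k = 0.0290 L mol⁻¹ min⁻¹)
    starting material + reagent → other mono adduct (k = 0.0220 L mol⁻¹ min⁻¹)
    reagent + first product → bis adduct (k = 0.0260 L mol⁻¹ min⁻¹)
    reagent + other mono adduct → bis adduct (k = 0.00980 L mol⁻¹ min⁻¹)
    gas ⇌ reagent, rate k5*(csat - [reagent]) (kL = 0.100 min⁻¹)
    first product ⇌ isomer of the product (K = 21.0, k = 0.00230 min⁻¹)

**Neighbour.** First product's forward half-life towards isomer of the product alone was 5.0 h, shorter than T, which was twice that. In the neighbouring flask, the same charge read at 12 h, T gave 43.5% of starting material, and that flask held 43.3%. First product in that flask stood at 12.2%, after a highest value of 12.6%.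

The numbers in the tables are simulated from invented constants; noise was put on by code.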